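**Strategy**

The tetrahydrofuran ring is divided into a three-atom O1–C5–C4 unit and a two-atom C2–C3 unit. Racemic 2-vinyloxirane supplies the first as a palladium-bound alkoxide–allyl dipole; dimethyl 3,4,5-trimethoxybenzylidenemalonate supplies the second as a doubly activated styrene. One ligand-controlled palladium-catalysed (3+2) cycloaddition forms O1–C2 and C3–C4, closes the ring and sets C4 and C2 (2,4-cis), converging both epoxide enantiomers. The vinyl group left on C4 is the latent carbinol carbon; the geminal diester at C3 is the latent, epimerisable CH2OH carbon. Decarboxylation under thermodynamic control, alkene cleavage, aryl addition, oxidation, reagent-controlled reduction and ester reduction complete the target.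

Key step: step 2

Assumption on the ligand: the (1R,2R) antipode of the diphosphine is written as the one that delivers (4R); this sense is a working model, and the (1S,2S) antipode is used instead if the first experiment shows the opposite sense.

Remark on descriptors: the ring is numbered O1, C2 (trimethoxyphenyl), C3, C4, C5 throughout. The CIP label of C2 changes from S (diester 7) to R (from 8 on), and that of C3 from R (ester) to S (CH2OH), without any change in geometry.

**Route**

Step 1
Reactants: 1 3,4,5-trimethoxybenzaldehyde; 2 dimethyl malonate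
Product: 3 dimethyl 2-(3,4,5-trimethoxybenzylidene)malonate
Conditions: piperidine (10 mol %), AcOH (10 mol %), toluene, reflux, Dean–Stark trap
Reagents that add atoms: none
Why: Knoevenagel condensation under amine–acid catalysis with azeotropic removal of water drives the aldol–dehydration to the conjugated diester; no stereocentre is formed and the two identical esters leave no alkene geometry to control.

Step 2
Reactants: 3 dimethyl 2-(3,4,5-trimethoxybenzylidene)malonate; 4 racemic 2-vinyloxirane
Product: 7 dimethyl (2S,4R)-4-ethenyl-2-(3,4,5-trimethoxyphenyl)oxolane-3,3-dicarboxylate (2,4-cis), via π-allylpalladium alkoxide zwitterion 5 (not isolated), via ring-open oxa-Michael malonate anion 6 (not isolated)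
Conditions: Pd2(dba)3·CHCl3 (2.5 mol %), (1R,2R)-N,N′-bis[2-(diphenylphosphanyl)benzoyl]cyclohexane-1,2-diamine (7.5 mol %), CH2Cl2, 25 °C, slow addition of 4 (1.5 equiv)
Reagents that add atoms: none
Why: Zerovalent palladium opens either enantiomer of 4 with inversion to zwitterion 5, whose diastereomeric π-allyl complexes interconvert by π–σ–π isomerisation at the CH2 terminus; the alkoxide adds reversibly to the benzylidene carbon of 3 (O1–C2, anion 6) and the malonate carbanion then attacks the substituted allyl carbon anti to palladium (C3–C4), releasing the catalyst. The closest known reaction type is the palladium-catalysed (3+2) cycloaddition of vinyl epoxides with doubly activated alkenes, combined with the dynamic kinetic asymmetric allylic alkylation of butadiene monoepoxide by diphosphine-ligated palladium. The one ring closes in a 5-exo mode, the carbanion attacking an allyl carbon whose other two allyl carbons stay outside the ring; attack at the CH2 terminus would require a seven-membered ring. C4 is set by the chiral diphosphine in the irreversible alkylation, which selects between the equilibrating π-allyl complexes; C2 is set relative to C4 because the oxa-Michael addition is reversible, so that the epimer of 6 able to close with the aryl group pseudo-equatorial and cis to the vinyl group should be drained preferentially. The step needs O-before-C bond formation and branched regioselectivity: the first is secured because the alkoxide is the only nucleophile in 5 and the alkene carries two esters, the second by the tether length. C3 carries two identical esters and is not yet a stereocentre; any 2,4-trans isomer is removed by chromatography.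

Step 3
Reactants: 7 dimethyl (2S,4R)-4-ethenyl-2-(3,4,5-trimethoxyphenyl)oxolane-3,3-dicarboxylate
Product: 9 methyl (2R,3R,4R)-4-ethenyl-2-(3,4,5-trimethoxyphenyl)oxolane-3-carboxylate (all-trans), via C3-epimer mixture of the monoester 8 (not isolated)
Conditions: LiCl (3 equiv), H2O (2 equiv), DMSO, 150 °C; crude, then NaOMe (0.2 equiv), MeOH, 25 °C
Reagents that add atoms: none
Why: Krapcho dealkoxycarbonylation (chloride attacks one ester methyl group, the carboxylate loses CO2, the enolate is protonated) should give a mixture at C3, and methoxide in methanol then equilibrates C3 through the ester enolate to the all-trans isomer, in which the ester avoids both cis-disposed neighbours on C2 and C4; C2 and C4 carry no acidic hydrogen, and ring-opening β-elimination from the enolate is stereoelectronically disfavoured (reverse of a 5-endo closure).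

Step 4
Reactants: 9 methyl (2R,3R,4R)-4-ethenyl-2-(3,4,5-trimethoxyphenyl)oxolane-3-carboxylate
Product: 11 methyl (2R,3R,4R)-4-formyl-2-(3,4,5-trimethoxyphenyl)oxolane-3-carboxylate, via vicinal diol 10 (not isolated)
Conditions: OsO4 (2 mol %), NaIO4 (4 equiv), 2,6-lutidine (2 equiv), dioxane–H2O 3:1, 25 °C
Reagents that add atoms: osmium tetroxide, O=[Os](=O)(=O)=O (catalytic carrier of the oxygen); sodium periodate, [Na+].[O-]I(=O)(=O)=O (terminal oxidant that resupplies it)
Why: Lemieux–Johnson oxidation (catalytic dihydroxylation of the only alkene, then periodate cleavage of diol 10, buffered with 2,6-lutidine) should leave the electron-rich arene, the benzylic ether and the ester untouched; no stereocentre is formed, C4 (now α to the aldehyde) already holds its thermodynamically preferred trans orientation, and the crude aldehyde is used at once.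

Step 5
Reactants: 11 methyl (2R,3R,4R)-4-formyl-2-(3,4,5-trimethoxyphenyl)oxolane-3-carboxylate; 12 4-bromo-1,2-dimethoxybenzene
Product: 14 methyl (2R,3R,4R)-4-[(3,4-dimethoxyphenyl)(hydroxy)methyl]-2-(3,4,5-trimethoxyphenyl)oxolane-3-carboxylate (both carbinol epimers), via 3,4-dimethoxyphenylmagnesium bromide 13 (not isolated)
Conditions: 12 (1.3 equiv), Mg, I2 (cat.), THF, 50 °C; then added to 11, THF, −78 °C; sat. aq NH4Cl
Reagents that add atoms: none
Why: Grignard addition at −78 °C discriminates the aldehyde from the methyl ester; the new carbinol centre is expected as a mixture (Felkin and chelate models disagree) and is deliberately corrected in steps 6 and 7, while the trans C3/C4 relationship prevents lactonisation of the alkoxide, which would require a trans-fused bicycle.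

Step 6
Reactants: 14 methyl (2R,3R,4R)-4-[(3,4-dimethoxyphenyl)(hydroxy)methyl]-2-(3,4,5-trimethoxyphenyl)oxolane-3-carboxylate
Product: 15 methyl (2R,3R,4R)-4-(3,4-dimethoxybenzoyl)-2-(3,4,5-trimethoxyphenyl)oxolane-3-carboxylate
Conditions: Dess–Martin periodinane (1.3 equiv), NaHCO3, CH2Cl2, 0 to 25 °C
Reagents that add atoms: none
Why: Dess–Martin oxidation under bicarbonate buffer converts both carbinol epimers into one aryl ketone without a base strong enough to enolise C4, which is in any case in its favoured trans arrangement; the carbinol stereocentre is erased on purpose.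

Step 7
Reactants: 15 methyl (2R,3R,4R)-4-(3,4-dimethoxybenzoyl)-2-(3,4,5-trimethoxyphenyl)oxolane-3-carboxylate
Product: 16 methyl (2R,3R,4R)-4-[(S)-(3,4-dimethoxyphenyl)(hydroxy)methyl]-2-(3,4,5-trimethoxyphenyl)oxolane-3-carboxylate
Conditions: (R)-2-methyl-CBS-oxazaborolidine (0.5 equiv), BH3·SMe2 (1.0 equiv), THF, −20 °C; MeOH quench
Reagents that add atoms: none
Why: Corey–Bakshi–Shibata reduction, in which the ketone binds the catalyst–borane complex with the aryl group as the large substituent, so that the (R)-oxazaborolidine should deliver hydride to the face giving the (S)-carbinol (the mirror image of the (S)-catalyst/acetophenone to (R)-alcohol outcome), while borane leaves the methyl ester intact.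

Step 8
Reactants: 16 methyl (2R,3R,4R)-4-[(S)-(3,4-dimethoxyphenyl)(hydroxy)methyl]-2-(3,4,5-trimethoxyphenyl)oxolane-3-carboxylate
Product: 17 (S)-(3,4-dimethoxyphenyl)[(2R,3S,4R)-3-(hydroxymethyl)-2-(3,4,5-trimethoxyphenyl)oxolan-4-yl]methanol (target)
Conditions: LiAlH4 (2.5 equiv), THF, 0 °C; aq potassium sodium tartrate work-up, no acid
Reagents that add atoms: none
Why: LiAlH4 reduces the methyl ester to the primary alcohol without touching any stereocentre, and the neutral tartrate work-up avoids ionisation of the acid-labile 4-alkoxybenzylic alcohol.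

**Compound list**

1 | 3,4,5-trimethoxybenzaldehyde | COc1cc(C=O)cc(OC)c1OC | starting material
2 | dimethyl malonate | COC(=O)CC(=O)OC | starting material
3 | dimethyl 2-(3,4,5-trimethoxybenzylidene)malonate | COC(=O)C(=Cc1cc(OC)c(OC)c(OC)c1)C(=O)OC | intermediate
4 | racemic 2-vinyloxirane | C=CC1CO1 | starting material
5 | π-allylpalladium alkoxide zwitterion from 4 (drawn in its η1 form, diphosphine on divalent palladium omitted) | [O-]C/C=C/C[Pd+] | intermediate
6 | ring-open oxa-Michael malonate anion (same drawing convention, benzylic centre not yet fixed) | COC(=O)[C-](C(=O)OC)C(OC/C=C/C[Pd+])c1cc(OC)c(OC)c(OC)c1 | intermediate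
7 | dimethyl (2S,4R)-4-ethenyl-2-(3,4,5-trimethoxyphenyl)oxolane-3,3-dicarboxylate | C=C[C@H]1CO[C@@H](c2cc(OC)c(OC)c(OC)c2)C1(C(=O)OC)C(=O)OC | intermediate
8 | methyl (2R,4R)-4-ethenyl-2-(3,4,5-trimethoxyphenyl)oxolane-3-carboxylate, mixture of C3 epimers | C=C[C@H]1CO[C@@H](c2cc(OC)c(OC)c(OC)c2)C1C(=O)OC | intermediate
9 | methyl (2R,3R,4R)-4-ethenyl-2-(3,4,5-trimethoxyphenyl)oxolane-3-carboxylate | C=C[C@H]1CO[C@@H](c2cc(OC)c(OC)c(OC)c2)[C@@H]1C(=O)OC | intermediate
10 | methyl (2R,3R,4R)-4-(1,2-dihydroxyethyl)-2-(3,4,5-trimethoxyphenyl)oxolane-3-carboxylate, both diol epimers | OCC(O)[C@H]1CO[C@@H](c2cc(OC)c(OC)c(OC)c2)[C@@H]1C(=O)OC | intermediate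
11 | methyl (2R,3R,4R)-4-formyl-2-(3,4,5-trimethoxyphenyl)oxolane-3-carboxylate | O=C[C@H]1CO[C@@H](c2cc(OC)c(OC)c(OC)c2)[C@@H]1C(=O)OC | intermediate
12 | 4-bromo-1,2-dimethoxybenzene | COc1ccc(Br)cc1OC | starting material
13 | 3,4-dimethoxyphenylmagnesium bromide | COc1ccc([Mg]Br)cc1OC | intermediate
14 | methyl (2R,3R,4R)-4-[(3,4-dimethoxyphenyl)(hydroxy)methyl]-2-(3,4,5-trimethoxyphenyl)oxolane-3-carboxylate, both carbinol epimers | COc1ccc(C(O)[C@H]2CO[C@@H](c3cc(OC)c(OC)c(OC)c3)[C@@H]2C(=O)OC)cc1OC | intermediate
15 | methyl (2R,3R,4R)-4-(3,4-dimethoxybenzoyl)-2-(3,4,5-trimethoxyphenyl)oxolane-3-carboxylate | COc1ccc(C(=O)[C@H]2CO[C@@H](c3cc(OC)c(OC)c(OC)c3)[C@@H]2C(=O)OC)cc1OC | intermediate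
16 | methyl (2R,3R,4R)-4-[(S)-(3,4-dimethoxyphenyl)(hydroxy)methyl]-2-(3,4,5-trimethoxyphenyl)oxolane-3-carboxylate | COc1ccc([C@@H](O)[C@H]2CO[C@@H](c3cc(OC)c(OC)c(OC)c3)[C@@H]2C(=O)OC)cc1OC | intermediate
17 | (S)-(3,4-dimethoxyphenyl)[(2R,3S,4R)-3-(hydroxymethyl)-2-(3,4,5-trimethoxyphenyl)oxolan-4-yl]methanol | COc1ccc([C@@H](O)[C@H]2CO[C@@H](c3cc(OC)c(OC)c(OC)c3)[C@@H]2CO)cc1OC | target

**Step count and risks**

Total step count: 8.
Longest linear sequence: 8 steps (1 → 3 → 7 → 9 → 11 → 14 → 15 → 16 → 17); the Grignard reagent 13 is made inside step 5.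

Steps most likely to fail:

1. Step 2 (key step). What may go wrong: insufficient discrimination by the ligand between the interconverting π-allyl complexes, capture before they have equilibrated, low 2,4-cis selectivity, or oligomerisation of the zwitterion if the oxa-Michael addition is slow. The fallback replaces ligand-controlled dynamic selection by chirality transfer from an enantiopure alkenyl epoxide, whose 1,3-disubstituted π-allyl complex cannot exchange faces by π–σ–π isomerisation. It sets out from 3 and commercial (E)-cinnamaldehyde. Sulfonium ylide methylenation of cinnamaldehyde (Me3S+ I−, NaH, DMSO–THF, 0 °C; Corey–Chaykovsky reaction) should give racemic 2-[(E)-2-phenylethenyl]oxirane F1. Hydrolytic kinetic resolution (the (salen)Co(OAc) complex of N,N′-bis(3,5-di-tert-butylsalicylidene)cyclohexane-1,2-diamine, antipode chosen to leave the (S)-epoxide; H2O, 0.55 equiv) leaves (S)-2-[(E)-2-phenylethenyl]oxirane F2. F2 and 3 with Pd(PPh3)4 (5 mol %) in THF at 40 °C should give, by double inversion and hence net retention at C4, dimethyl (2S,4R)-4-[(E)-2-phenylethenyl]-2-(3,4,5-trimethoxyphenyl)oxolane-3,3-dicarboxylate F3. The conditions of step 3 convert F3, through the C3-epimer mixture of the styryl monoester F4, into methyl (2R,3R,4R)-4-[(E)-2-phenylethenyl]-2-(3,4,5-trimethoxyphenyl)oxolane-3-carboxylate F5. The conditions of step 4 cleave the styryl alkene through the phenyl-substituted vicinal diol F6, and the route is rejoined at aldehyde 11.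

2. Step 7. What may go wrong: erosion or reversal of reagent control, because the ketone is α-branched and already chiral (mismatched pairing), so that both carbinol epimers form. The fallback gives up reagent control for separation with recycling. From 15, NaBH4 (MeOH–CH2Cl2, −40 °C) reduces only the ketone under substrate control. Product 16 and its carbinol epimer, methyl (2R,3R,4R)-4-[(R)-(3,4-dimethoxyphenyl)(hydroxy)methyl]-2-(3,4,5-trimethoxyphenyl)oxolane-3-carboxylate F7, are diastereomers and should separate on silica. F7 is returned to 15 with Dess–Martin periodinane and reduced again, so that material converges on 16, where the route is rejoined.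

3. Step 5. What may go wrong: deprotonation of the α-branched aldehyde by the basic aryl Grignard reagent (loss of material, aldol products) or competing attack at the methyl ester. The fallback is a non-basic Nozaki–Hiyama–Kishi coupling. From 11, commercial 4-iodo-1,2-dimethoxybenzene with CrCl2 (4 equiv) and NiCl2 (2 mol %) in DMF at 25 °C should give the same carbinol mixture 14, where the route is rejoined; no new compound is made on the way (entry F0).

**Further compounds**

F1 | step 2 | racemic 2-[(E)-2-phenylethenyl]oxirane | c1ccccc1/C=C/C1CO1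
F2 | step 2 | (S)-2-[(E)-2-phenylethenyl]oxirane | c1ccccc1/C=C/[C@H]1CO1
F3 | step 2 | dimethyl (2S,4R)-4-[(E)-2-phenylethenyl]-2-(3,4,5-trimethoxyphenyl)oxolane-3,3-dicarboxylate | c1ccccc1/C=C/[C@H]2CO[C@@H](c3cc(OC)c(OC)c(OC)c3)C2(C(=O)OC)C(=O)OC
F4 | step 2 | methyl (2R,4R)-4-[(E)-2-phenylethenyl]-2-(3,4,5-trimethoxyphenyl)oxolane-3-carboxylate, mixture of C3 epimers | c1ccccc1/C=C/[C@H]2CO[C@@H](c3cc(OC)c(OC)c(OC)c3)C2C(=O)OC
F5 | step 2 | methyl (2R,3R,4R)-4-[(E)-2-phenylethenyl]-2-(3,4,5-trimethoxyphenyl)oxolane-3-carboxylate | c1ccccc1/C=C/[C@H]2CO[C@@H](c3cc(OC)c(OC)c(OC)c3)[C@@H]2C(=O)OC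
F6 | step 2 | methyl (2R,3R,4R)-4-(1,2-dihydroxy-2-phenylethyl)-2-(3,4,5-trimethoxyphenyl)oxolane-3-carboxylate, diol epimers | OC(c1ccccc1)C(O)[C@H]2CO[C@@H](c3cc(OC)c(OC)c(OC)c3)[C@@H]2C(=O)OC
F7 | step 7 | methyl (2R,3R,4R)-4-[(R)-(3,4-dimethoxyphenyl)(hydroxy)methyl]-2-(3,4,5-trimethoxyphenyl)oxolane-3-carboxylate | COc1ccc([C@H](O)[C@H]2CO[C@@H](c3cc(OC)c(OC)c(OC)c3)[C@@H]2C(=O)OC)cc1OC
F0 | step 5 | none | none
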